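Compounds are numbered 1–18 in the order of the steps. Unprimed atom numbers (O1, C2, C3, C3a–C7a) belong to the first dihydrobenzofuran with benzo ring A. Primed numbers belong to the second dihydrobenzofuran with benzo ring B.

## Analysis of the target

The target consists of two trans-2,3-diaryl-2,3-dihydrobenzofurans joined through ring B. The first carries a 4-hydroxyphenyl group on C2, ring B on C3, an (E)-4-hydroxystyryl group on C4 and a hydroxyl on C6. The second is fused to ring B through O1'–C7a' and C3a', is bonded to C3 through C5', and carries a hydroxyl on C7', a 3,5-dihydroxyphenyl group on C3' and a 4-hydroxyphenyl group on C2'. There are four stereocentres in two trans pairs, (2S,3S) and (2'R,3'R). The pairs have opposite sense and are separated by ring B, so neither can direct the other and each needs its own absolute control. Sensitive features are the seven free phenols, the E-stilbene, and the two benzylic C–O bonds at C2 and C2', which ionise under acid because each is para-related to an oxygenated aryl ring. The difficulty is to form two crowded C–C/C–O bond pairs with control of regiochemistry and absolute configuration, and then to free seven phenols without acid damage. The strategy rests on ring A: C3a lies between C7a (bearing O1) and C4, with oxygen at C6, which is the pattern of a 5-alkoxyresorcinol with a carbene on its central carbon, provided the C4 substituent starts as oxygen. O1–C7a–C3a is then a three-atom unit that can be added across the C2=C3 double bond of a stilbene, and ring B repeats the same unit (O1'–C7a'–C3a') as the carbene form of an ortho-aminophenol.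

## Retrosynthetic reasoning

**18 from 17.** The seven O–methyl bonds are cut last. Methyl ethers are inert to carbenoids, hydrogenation, nitrosating agents and palladium, and a 4-methoxyphenyl group is the strong donor that the carbene steps need on one alkene end. The forward step must cleave seven aryl methyl ethers with a boron trihalide while sparing the stilbene and the two benzylic ethers.

**17 from 15 and 16.** The bond from C4 to the vinyl carbon is cut. C4 is an oxygen-bearing carbon in the carbene precursor, so its triflate is the natural handle. Placing this coupling after both annulations keeps the alkene away from the carbenoids and from the hydrogenation. The forward reaction is an alkenyl–aryl cross-coupling at a position ortho to the ring fusion, with retention of E geometry.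

**15 from 13 and 14.** C3a'–C3' and O1'–C2' are cut together, the same pair of bonds as in the key step. In 14 the 4-methoxyphenyl end stabilises positive charge and the 3,5-dimethoxyphenyl end does not, so the carbon bearing the latter bonds to the carbenoid. The catalyst enantiomer is chosen separately for this ring because C3' has the opposite sense to C3. Attaching the second ring after the first is required: a fused dihydrofuran oxygen para to the alkene would make both alkene ends donors in the key step.

**13 from 12 from 11.** The diazo group of 13 comes from the amine of 12 by nitrosation. The amine and phenol of 12 come from the nitro group and benzyl ether of 11 in one hydrogenation. Carrying the nitro group from the start fixes the position of the nitrogen on ring B and makes that ring electron-poor during the key step.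

**11 from 6 and 10 (key disconnection).** C3a–C3 and O1–C2 are cut. This removes one ring, two skeletal bonds and both stereocentres of the first dihydrobenzofuran in a single step and leads to two simple fragments. The second flanking oxygen is already a triflate in 6, so neither the diazo compound nor the product has an O–H group that could intercept the carbenoid, and the coupling handle at C4 is in place. The forward reaction must bond the carbenoid carbon to the alkene carbon bearing the nitroaryl ring, close the ketone oxygen on the 4-methoxybenzylic carbon in a trans sense, and select one alkene face.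

**10 from 8 and 9; 8 from 7.** The stilbene double bond is cut by olefination of an aldehyde with a benzylphosphonate, which gives the E isomer. Aldehyde 8 is the benzyl ether of 7.

**6 from 5 from 3 from 2 from 1.** The triflate of 6 is made by O-sulfonylation of one of the two equivalent oxygens of 5. The diazo group of 5 is made from the amine of 3 by nitrosation rather than by electrophilic diazo transfer to the resorcinol: in a 5-alkoxyresorcinol the carbons between a hydroxyl and the alkoxy group compete with the carbon between the two hydroxyls, so the site of attack is not reliable. The nitrogen is placed without ambiguity by the nitro group of 1, whose two ortho fluorides are exchanged for benzyloxy groups (2) and then unmasked together with the nitro group (3).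

## Alternatives that were turned down

**Alternative 1: boron homologations for C3' and C2'.**
- Disconnection: in the second dihydrobenzofuran, C3'–C2' and the C2'–aryl bond are made on boron; O1'–C7a' is closed later from an aryl bromide.
- Forward key step: the diarylmethyl boronic ester A2, carrying a C2-symmetric chiral diol, is homologated with a halomethyl carbenoid, so that C3' migrates from boron to carbon with loss of chloride. An aryl Grignard reagent then displaces the second chloride through the ate complex with inversion and gives A1.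
- For it: each centre is set by the diol on boron in a predictable sense, and nothing depends on alkene polarisation. On stereochemical predictability at C2'/C3' it is stronger than the chosen route.
- Against it: it builds only the second dihydrobenzofuran. Ring B of A1 has no handle at C5' for the first one. Each centre costs its own cryogenic homologation with a stoichiometric chiral diol. The migrating group is a hindered diarylmethyl carbon, benzylic α-chloro boronic esters epimerise by chloride exchange, and oxidation and ring closure still follow.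
- Comparison: the chosen strategy makes two bonds, the ring and both centres in one catalytic step from a stilbene, and the same operation serves for both dihydrofurans.

**Alternative 2: ring A grown by Danheiser benzannulation.**
- Disconnection: ring A itself is taken apart (C3a–C4, C3a–C7a, C6–C7, C5–C6).
- Forward key step: irradiation of the α-diazo dienone A4 causes a Wolff shift to a vinylketene. This adds [2+2] to the tethered ethynyl ether, and 4π opening, 6π closure and tautomerisation give phenol A3.
- For it: the substitution pattern of ring A follows from the pericyclic sequence, with no regiochemical question, and the stilbene arm and a free C6 hydroxyl are already present. On ring A regiocontrol it is stronger.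
- Against it: the cascade sets no stereocentre, so C2 and C3 must be made beforehand in an acyclic precursor by separate asymmetric chemistry. The ethynyl ether of a secondary benzylic alcohol is thermally fragile. Irradiating a substrate with a conjugated aryl diene invites E/Z isomerisation and cycloaddition. The second dihydrobenzofuran still has to be added.
- Comparison: the chosen strategy forms the ring and its two centres together and is shorter.

**Alternative 3: dihydrocoumarin as temporary ring with anodic decarboxylation.**
- Disconnection: O1'–C2' of the second dihydrobenzofuran, with loss of a carboxyl carbon.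
- Forward key step: lactone A6 is opened with one equivalent of a quaternary ammonium hydroxide. Anodic non-Kolbe oxidation of the arylacetate causes decarboxylation to the 4-methoxybenzylic cation at C2', which the ring B phenol captures to give A5.
- For it: C3' can be set beforehand by asymmetric conjugate arylation of a coumarin, the trans ring then follows from substrate control, and the ester at C5' is a useful handle. On control of C3' by well-established catalysis it is stronger.
- Against it: a phenolate and several methoxyarenes are oxidised more easily than a carboxylate, so the chemoselectivity of the anodic step is doubtful. Only the second dihydrobenzofuran is made. When ring B already carries the fused ether oxygen, an alkene attached at C5' is no longer polarised in one direction, which blocks a clean construction of the first ring afterwards.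
- Comparison: the chosen strategy uses one bond-forming logic for both rings and needs fewer steps.

Key step: step 7

Assumptions (remarks on the chemistry):
- The enantiomer of Rh2(PTTL)4 (dirhodium tetrakis[N-phthaloyl-tert-leucinate]) that gives (2S,3S) is used in step 7, and the one that gives (2R,3R) in step 10.
- Compound 1 is taken to be a catalogue compound.

## Route

Step 1
Reactants: 1 1,3-difluoro-5-methoxy-2-nitrobenzene
Product: 2 1,3-bis(benzyloxy)-5-methoxy-2-nitrobenzene
Conditions: BnOH (2.3 equiv), NaH (2.3 equiv), THF, 0 °C → 50 °C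
Reagents that add atoms: benzyl alcohol, OCc1ccccc1
Why: Nucleophilic aromatic substitution; both fluorides are ortho to the nitro group and are displaced by benzyloxide far faster than the para methoxy group, so the nitrogen ends up between the two future hydroxyls without any regiochemical question.

Step 2
Reactants: 2 1,3-bis(benzyloxy)-5-methoxy-2-nitrobenzene
Product: 3 2-amino-5-methoxybenzene-1,3-diol hydrochloride
Conditions: H2 (1 atm), Pd/C, HCl (1.1 equiv), MeOH, rt; filtered under argon
Reagents that add atoms: hydrogen chloride, Cl
Why: Catalytic hydrogenation reduces the nitro group and hydrogenolyses both benzyl ethers in one operation; HCl traps the oxidation-prone aminoresorcinol as its salt.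

Step 3
Reactants: 3 2-amino-5-methoxybenzene-1,3-diol hydrochloride
Product: 5 2-diazo-3-hydroxy-5-methoxycyclohexa-3,5-dien-1-one, via diazonium chloride 4 (not isolated)
Conditions: NaNO2 (1.0 equiv), 1 M aq. HCl, 0 °C, dark; then NaOAc to pH 5
Reagents that add atoms: sodium nitrite, [Na+].[O-]N=O
Why: Diazotisation of an ortho-aminophenol; N-nitrosation of the amine should outrun C-nitrosation of the ring, the diazonium group then deactivates the ring, and loss of a proton from one of the two equivalent hydroxyls on buffering gives the neutral quinone diazide.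

Step 4
Reactants: 5 2-diazo-3-hydroxy-5-methoxycyclohexa-3,5-dien-1-one
Product: 6 6-diazo-3-methoxy-5-oxocyclohexa-1,3-dien-1-yl trifluoromethanesulfonate
Conditions: Tf2O (1.05 equiv), pyridine, CH2Cl2, −40 → 0 °C, dark
Reagents that add atoms: trifluoromethanesulfonic anhydride, O=S(=O)(OS(=O)(=O)C(F)(F)F)C(F)(F)F
Why: O-Sulfonylation of an acidic hydroxyl; after deprotonation the two oxygens are equivalent, and the product is a neutral diazonium phenolate that is a much poorer nucleophile than the anion, so the reaction should stop at the monotriflate. This removes the only O–H group from the carbene step and places the later coupling handle on C4.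

Step 5
Reactants: 7 4-hydroxy-3-methoxy-5-nitrobenzaldehyde (5-nitrovanillin)
Product: 8 4-(benzyloxy)-3-methoxy-5-nitrobenzaldehyde
Conditions: BnBr, K2CO3, DMF, 60 °C
Reagents that add atoms: benzyl bromide, BrCc1ccccc1
Why: Williamson etherification of the nitrophenoxide; the benzyl group masks the phenol and will later leave in the same hydrogenation that reduces the nitro group.

Step 6
Reactants: 8 4-(benzyloxy)-3-methoxy-5-nitrobenzaldehyde; 9 diethyl (4-methoxybenzyl)phosphonate
Product: 10 (E)-2-(benzyloxy)-1-methoxy-5-[2-(4-methoxyphenyl)ethenyl]-3-nitrobenzene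
Conditions: KOtBu, THF, 0 °C → rt
Reagents that add atoms: none
Why: Horner–Wadsworth–Emmons olefination of a semi-stabilised benzylphosphonate anion with an electron-poor aryl aldehyde, which should give the E-stilbene.

Step 7
Reactants: 6 6-diazo-3-methoxy-5-oxocyclohexa-1,3-dien-1-yl trifluoromethanesulfonate; 10 (E)-2-(benzyloxy)-1-methoxy-5-[2-(4-methoxyphenyl)ethenyl]-3-nitrobenzene
Product: 11 (2S,3S)-3-[4-(benzyloxy)-3-methoxy-5-nitrophenyl]-6-methoxy-2-(4-methoxyphenyl)-2,3-dihydro-1-benzofuran-4-yl trifluoromethanesulfonate
Conditions: Rh2(PTTL)4 (2 mol %, whichever enantiomer delivers (2S,3S)-11), 10 (2 equiv), PhCF3–CH2Cl2, 40 °C, slow addition of 6, dark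
Reagents that add atoms: none
Why: Rh2(PTTL)4 expels N2 from 6 and gives an electrophilic carbenoid at the future C3a; the stilbene attacks it through the carbon that carries the nitro-substituted aryl ring, because only the other alkene carbon can take up positive charge next to the 4-methoxyphenyl ring, and this forms C3a–C3. The ketone oxygen next to the carbenoid carbon then closes on the 4-methoxybenzylic carbon (5-exo-trig capture of the cation, directly or after opening of a spiro cyclopropane at its donor-substituted bond), which forms O1–C2 and leaves ring A aromatic without further tautomerisation. The closest known reaction type is the dirhodium tetracarboxylate-catalysed formal [3+2] annulation of cyclic 2-diazo-1,3-dicarbonyl compounds and ortho-quinone diazides with styrenes and enol ethers to dihydrofurans; a 1,2-diarylalkene is a more hindered member of the same alkene class. C3 is set in the C–C bond-forming event on the metal, where the chiral carboxylate ligands decide which alkene face is presented (catalyst control). C2 is set in the ring closure, which places the 4-methoxyphenyl group anti to the C3 aryl group, so the trans ring follows from the E-alkene and from the benzylic cation (substrate control). The step needs regioselectivity, secured by the strong donor on one alkene end against a nitro group and a flanked, twisted benzyloxy group on the other; it needs chemoselectivity, secured by the absence of any O–H group and by slow addition of 6 to an excess of 10; and it needs a single closing oxygen, which is all that 6 offers.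

Step 8
Reactants: 11 (2S,3S)-3-[4-(benzyloxy)-3-methoxy-5-nitrophenyl]-6-methoxy-2-(4-methoxyphenyl)-2,3-dihydro-1-benzofuran-4-yl trifluoromethanesulfonate
Product: 12 (2S,3S)-3-(3-amino-4-hydroxy-5-methoxyphenyl)-6-methoxy-2-(4-methoxyphenyl)-2,3-dihydro-1-benzofuran-4-yl trifluoromethanesulfonate
Conditions: H2 (1 atm), Pd/C, EtOAc–EtOH, rt
Reagents that add atoms: none
Why: Hydrogenation reduces the aryl nitro group and cleaves the benzyl aryl ether to give the ortho-aminophenol; aryl triflates and cyclic secondary benzylic aryl ethers (as in 2-arylchromans) normally survive neutral hydrogenation at atmospheric pressure, and the methyl ethers are inert.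

Step 9
Reactants: 12 (2S,3S)-3-(3-amino-4-hydroxy-5-methoxyphenyl)-6-methoxy-2-(4-methoxyphenyl)-2,3-dihydro-1-benzofuran-4-yl trifluoromethanesulfonate
Product: 13 (2S,3S)-3-(3-diazo-5-methoxy-4-oxocyclohexa-1,5-dien-1-yl)-6-methoxy-2-(4-methoxyphenyl)-2,3-dihydro-1-benzofuran-4-yl trifluoromethanesulfonate
Conditions: t-BuONO, AcOH, THF, 0 °C, dark; aq. NaHCO3 work-up
Reagents that add atoms: tert-butyl nitrite, CC(C)(C)ON=O
Why: Diazotisation of the ortho-aminophenol with an alkyl nitrite under weak acid, followed by loss of the phenolic proton, gives the ortho-quinone diazide; no other group in 12 should react with the nitrosating agent under these conditions.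

Step 10
Reactants: 13 (2S,3S)-3-(3-diazo-5-methoxy-4-oxocyclohexa-1,5-dien-1-yl)-6-methoxy-2-(4-methoxyphenyl)-2,3-dihydro-1-benzofuran-4-yl trifluoromethanesulfonate; 14 (E)-1,3-dimethoxy-5-[2-(4-methoxyphenyl)ethenyl]benzene
Product: 15 (2S,3S)-3-[(2R,3R)-3-(3,5-dimethoxyphenyl)-7-methoxy-2-(4-methoxyphenyl)-2,3-dihydro-1-benzofuran-5-yl]-6-methoxy-2-(4-methoxyphenyl)-2,3-dihydro-1-benzofuran-4-yl trifluoromethanesulfonate
Conditions: Rh2(PTTL)4 (2 mol %, whichever enantiomer delivers the (2'R,3'R) pair of 15), 14 (3 equiv), PhCF3, 40 °C, slow addition of 13, dark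
Reagents that add atoms: none
Why: Second use of the dirhodium-catalysed formal [3+2] annulation of an ortho-quinone diazide with an aryl alkene: the carbenoid carbon (C3a') bonds to the alkene carbon bearing the 3,5-dimethoxyphenyl ring, and the carbonyl oxygen closes on the 4-methoxybenzylic carbon C2' anti to the C3' aryl group. The chosen catalyst enantiomer selects the alkene face opposite to that in step 7, so C3' and C2' should be set as (R,R) independently of the distant C2/C3 pair.

Step 11
Reactants: 15 (2S,3S)-3-[(2R,3R)-3-(3,5-dimethoxyphenyl)-7-methoxy-2-(4-methoxyphenyl)-2,3-dihydro-1-benzofuran-5-yl]-6-methoxy-2-(4-methoxyphenyl)-2,3-dihydro-1-benzofuran-4-yl trifluoromethanesulfonate; 16 2-[(E)-2-(4-methoxyphenyl)ethenyl]-4,4,5,5-tetramethyl-1,3,2-dioxaborolane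
Product: 17 (2R,3R)-3-(3,5-dimethoxyphenyl)-7-methoxy-5-[(2S,3S)-6-methoxy-2-(4-methoxyphenyl)-4-[(E)-2-(4-methoxyphenyl)ethenyl]-2,3-dihydro-1-benzofuran-3-yl]-2-(4-methoxyphenyl)-2,3-dihydro-1-benzofuran
Conditions: Pd(OAc)2, SPhos, K3PO4, toluene–H2O, 80 °C
Reagents that add atoms: none
Why: Suzuki–Miyaura coupling of the aryl triflate with an E-alkenylboronic ester, with retention of alkene geometry; a bulky electron-rich biarylphosphine is chosen because the triflate sits ortho to the ring fusion on an electron-rich ring.

Step 12
Reactants: 17 (2R,3R)-3-(3,5-dimethoxyphenyl)-7-methoxy-5-[(2S,3S)-6-methoxy-2-(4-methoxyphenyl)-4-[(E)-2-(4-methoxyphenyl)ethenyl]-2,3-dihydro-1-benzofuran-3-yl]-2-(4-methoxyphenyl)-2,3-dihydro-1-benzofuran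
Product: 18 (2R,3R)-3-(3,5-dihydroxyphenyl)-2-(4-hydroxyphenyl)-5-[(2S,3S)-6-hydroxy-2-(4-hydroxyphenyl)-4-[(E)-2-(4-hydroxyphenyl)ethenyl]-2,3-dihydro-1-benzofuran-3-yl]-2,3-dihydro-1-benzofuran-7-ol (CNP0172909.1)
Conditions: BBr3 (excess), CH2Cl2, −78 → 0 °C; cold aq. NaHCO3
Reagents that add atoms: none
Why: Lewis-acid cleavage of aryl methyl ethers by bromide attack on the O-methyl group of the boron complex; the ring aryl–O bonds of the two dihydrofurans are not cleaved, and C2/C2' can at most re-close to the favoured trans arrangement because C3 and C3' cannot epimerise.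

## Compound list

1 | 1,3-difluoro-5-methoxy-2-nitrobenzene | COc1cc(F)c([N+](=O)[O-])c(F)c1 | starting material
2 | 1,3-bis(benzyloxy)-5-methoxy-2-nitrobenzene | COc1cc(OCc2ccccc2)c([N+](=O)[O-])c(OCc2ccccc2)c1 | intermediate
3 | 2-amino-5-methoxybenzene-1,3-diol hydrochloride | COc1cc(O)c(N)c(O)c1.Cl | intermediate
4 | 2,6-dihydroxy-4-methoxybenzenediazonium chloride (formed in the flask) | COc1cc(O)c([N+]#N)c(O)c1.[Cl-] | intermediate
5 | 2-diazo-3-hydroxy-5-methoxycyclohexa-3,5-dien-1-one | [N-]=[N+]=C1C(=O)C=C(OC)C=C1O | intermediate
6 | 6-diazo-3-methoxy-5-oxocyclohexa-1,3-dien-1-yl trifluoromethanesulfonate | [N-]=[N+]=C1C(=O)C=C(OC)C=C1OS(=O)(=O)C(F)(F)F | intermediate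
7 | 4-hydroxy-3-methoxy-5-nitrobenzaldehyde | COc1cc(C=O)cc([N+](=O)[O-])c1O | starting material
8 | 4-(benzyloxy)-3-methoxy-5-nitrobenzaldehyde | COc1cc(C=O)cc([N+](=O)[O-])c1OCc1ccccc1 | intermediate
9 | diethyl (4-methoxybenzyl)phosphonate | CCOP(=O)(OCC)Cc1ccc(OC)cc1 | starting material
10 | (E)-2-(benzyloxy)-1-methoxy-5-[2-(4-methoxyphenyl)ethenyl]-3-nitrobenzene | COc1ccc(/C=C/c2cc(OC)c(OCc3ccccc3)c([N+](=O)[O-])c2)cc1 | intermediate
11 | (2S,3S)-3-[4-(benzyloxy)-3-methoxy-5-nitrophenyl]-6-methoxy-2-(4-methoxyphenyl)-2,3-dihydro-1-benzofuran-4-yl trifluoromethanesulfonate | FC(F)(F)S(=O)(=O)Oc1cc(OC)cc2c1[C@H](c1cc(OC)c(OCc3ccccc3)c([N+](=O)[O-])c1)[C@@H](c1ccc(OC)cc1)O2 | intermediate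
12 | (2S,3S)-3-(3-amino-4-hydroxy-5-methoxyphenyl)-6-methoxy-2-(4-methoxyphenyl)-2,3-dihydro-1-benzofuran-4-yl trifluoromethanesulfonate | FC(F)(F)S(=O)(=O)Oc1cc(OC)cc2c1[C@H](c1cc(OC)c(O)c(N)c1)[C@@H](c1ccc(OC)cc1)O2 | intermediate
13 | (2S,3S)-3-(3-diazo-5-methoxy-4-oxocyclohexa-1,5-dien-1-yl)-6-methoxy-2-(4-methoxyphenyl)-2,3-dihydro-1-benzofuran-4-yl trifluoromethanesulfonate | FC(F)(F)S(=O)(=O)Oc1cc(OC)cc2c1[C@H](C1=CC(=[N+]=[N-])C(=O)C(OC)=C1)[C@@H](c1ccc(OC)cc1)O2 | intermediate
14 | (E)-1,3-dimethoxy-5-[2-(4-methoxyphenyl)ethenyl]benzene | COc1ccc(/C=C/c2cc(OC)cc(OC)c2)cc1 | starting material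
15 | (2S,3S)-3-[(2R,3R)-3-(3,5-dimethoxyphenyl)-7-methoxy-2-(4-methoxyphenyl)-2,3-dihydro-1-benzofuran-5-yl]-6-methoxy-2-(4-methoxyphenyl)-2,3-dihydro-1-benzofuran-4-yl trifluoromethanesulfonate | FC(F)(F)S(=O)(=O)Oc2cc(OC)cc3c2[C@H](c2cc(OC)c4c(c2)[C@@H](c2cc(OC)cc(OC)c2)[C@H](c2ccc(OC)cc2)O4)[C@@H](c2ccc(OC)cc2)O3 | intermediate
16 | 2-[(E)-2-(4-methoxyphenyl)ethenyl]-4,4,5,5-tetramethyl-1,3,2-dioxaborolane | COc1ccc(/C=C/B2OC(C)(C)C(C)(C)O2)cc1 | starting material
17 | (2R,3R)-3-(3,5-dimethoxyphenyl)-7-methoxy-5-[(2S,3S)-6-methoxy-2-(4-methoxyphenyl)-4-[(E)-2-(4-methoxyphenyl)ethenyl]-2,3-dihydro-1-benzofuran-3-yl]-2-(4-methoxyphenyl)-2,3-dihydro-1-benzofuran | COc1ccc(/C=C/c2cc(OC)cc3c2[C@H](c2cc(OC)c4c(c2)[C@@H](c2cc(OC)cc(OC)c2)[C@H](c2ccc(OC)cc2)O4)[C@@H](c2ccc(OC)cc2)O3)cc1 | intermediate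
18 | (2R,3R)-3-(3,5-dihydroxyphenyl)-2-(4-hydroxyphenyl)-5-[(2S,3S)-6-hydroxy-2-(4-hydroxyphenyl)-4-[(E)-2-(4-hydroxyphenyl)ethenyl]-2,3-dihydro-1-benzofuran-3-yl]-2,3-dihydro-1-benzofuran-7-ol | Oc1ccc(/C=C/c2cc(O)cc3c2[C@H](c2cc(O)c4c(c2)[C@@H](c2cc(O)cc(O)c2)[C@H](c2ccc(O)cc2)O4)[C@@H](c2ccc(O)cc2)O3)cc1 | target

## Step count and risk

Total step count: 12. Longest linear sequence: 10 steps (steps 1–4 and 7–12, from 1 to 18). Steps 5–6 form a two-step side branch; 14 and 16 are bought.

Least certain steps:

**Step 7 (key step).** The most likely failure is poor discrimination between the two alkene faces: the C–C bond forms through an open, polar transition state in which the stilbene may sit far from the chiral ligands. A second concern is slow capture of the carbenoid by a stilbene that is deactivated at its nitroaryl end, so that ring contraction by Wolff rearrangement or carbene dimerisation compete. Fallback: absolute configuration is obtained by resolution instead of catalysis. Setting out from 6 and 10, the annulation is run with achiral Rh2(esp)2, which should give the trans product as a racemate of 11 and its mirror image, (2R,3R)-3-[4-(benzyloxy)-3-methoxy-5-nitrophenyl]-6-methoxy-2-(4-methoxyphenyl)-2,3-dihydro-1-benzofuran-4-yl trifluoromethanesulfonate F1. Preparative chromatography on a chiral stationary phase separates the two, and the route is rejoined at 11.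

**Step 10.** The electrophilic carbenoid may attack the electron-rich 3,5-dimethoxyphenyl ring of 14 (aromatic substitution) instead of the alkene, and catalyst control over the distant, pre-existing centres may be incomplete. Fallback: the competing ring is switched off by a different partner. Purchased (E)-5-[2-(4-methoxyphenyl)ethenyl]benzene-1,3-diol F2 is acetylated (Ac2O, pyridine) to (E)-5-[2-(4-methoxyphenyl)ethenyl]-1,3-phenylene diacetate F3, whose resorcinol ring is deactivated while the alkene keeps its polarisation. Annulation of 13 with it under Rh2(PTTL)4 of the required handedness should give (2S,3S)-3-[(2R,3R)-3-(3,5-diacetoxyphenyl)-7-methoxy-2-(4-methoxyphenyl)-2,3-dihydro-1-benzofuran-5-yl]-6-methoxy-2-(4-methoxyphenyl)-2,3-dihydro-1-benzofuran-4-yl trifluoromethanesulfonate F4. Coupling with 16 under the aqueous basic conditions of step 11 also cleaves the acetates and should give 5-[(2R,3R)-7-methoxy-5-[(2S,3S)-6-methoxy-2-(4-methoxyphenyl)-4-[(E)-2-(4-methoxyphenyl)ethenyl]-2,3-dihydro-1-benzofuran-3-yl]-2-(4-methoxyphenyl)-2,3-dihydro-1-benzofuran-3-yl]benzene-1,3-diol F5. Cleavage of its five methyl ethers with BBr3 rejoins the route at 18.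

**Step 12.** Acid formed during demethylation or quench may protonate the stilbene, after which ring B on C3 can close onto the resulting benzylic cation to a seven-membered ring; ionisation of the C2–O1 and C2'–O1' bonds is a second acid-driven pathway. Fallback: the methyl ethers are removed before the alkene exists. Setting out from 15, BBr3 should give the hexaphenol (2S,3S)-3-[(2R,3R)-3-(3,5-dihydroxyphenyl)-7-hydroxy-2-(4-hydroxyphenyl)-2,3-dihydro-1-benzofuran-5-yl]-6-hydroxy-2-(4-hydroxyphenyl)-2,3-dihydro-1-benzofuran-4-yl trifluoromethanesulfonate F6, since aryl triflates are inert to this reagent. Suzuki–Miyaura coupling of the unprotected polyphenol with the catalogue boronic ester 4-[(E)-2-(4,4,5,5-tetramethyl-1,3,2-dioxaborolan-2-yl)ethenyl]phenol F7 (Pd(OAc)2, SPhos, excess K3PO4, dioxane–H2O, argon) then rejoins the route at 18.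

**Step 4.** The triflyloxy quinone diazide may lose nitrogen or be sulfonylated a second time during preparation or isolation. Fallback: the order of events is changed. Setting out from 5, the annulation with 10 is run on the free hydroxy compound (Rh2(PTTL)4 of the handedness that delivers F8, slow addition of 5 to a larger excess of 10) to give (2S,3S)-3-[4-(benzyloxy)-3-methoxy-5-nitrophenyl]-6-methoxy-2-(4-methoxyphenyl)-2,3-dihydro-1-benzofuran-4-ol F8. This phenol is then triflated (Tf2O, pyridine), rejoining the route at 11. The price is possible O–H insertion of the carbenoid into the phenolic product.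

**Step 8.** Over-reduction may occur: hydrogenolysis of the benzylic C2–O1 bond or of the aryl–triflate bond. Fallback: the two events are separated and no hydrogenolysis catalyst is used. Setting out from 11, the nitro group is reduced with Zn and NH4Cl (EtOH–H2O) to (2S,3S)-3-[3-amino-4-(benzyloxy)-5-methoxyphenyl]-6-methoxy-2-(4-methoxyphenyl)-2,3-dihydro-1-benzofuran-4-yl trifluoromethanesulfonate F9. The benzyl ether is then cleaved with BCl3 and pentamethylbenzene at −78 °C, rejoining the route at 12.

Further compounds
F1 | step 7 | (2R,3R)-3-[4-(benzyloxy)-3-methoxy-5-nitrophenyl]-6-methoxy-2-(4-methoxyphenyl)-2,3-dihydro-1-benzofuran-4-yl trifluoromethanesulfonate | FC(F)(F)S(=O)(=O)Oc1cc(OC)cc2c1[C@@H](c1cc(OC)c(OCc3ccccc3)c([N+](=O)[O-])c1)[C@H](c1ccc(OC)cc1)O2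
F2 | step 10 | (E)-5-[2-(4-methoxyphenyl)ethenyl]benzene-1,3-diol (purchased) | COc1ccc(/C=C/c2cc(O)cc(O)c2)cc1
F3 | step 10 | (E)-5-[2-(4-methoxyphenyl)ethenyl]-1,3-phenylene diacetate | COc1ccc(/C=C/c2cc(OC(C)=O)cc(OC(C)=O)c2)cc1
F4 | step 10 | (2S,3S)-3-[(2R,3R)-3-(3,5-diacetoxyphenyl)-7-methoxy-2-(4-methoxyphenyl)-2,3-dihydro-1-benzofuran-5-yl]-6-methoxy-2-(4-methoxyphenyl)-2,3-dihydro-1-benzofuran-4-yl trifluoromethanesulfonate | FC(F)(F)S(=O)(=O)Oc2cc(OC)cc3c2[C@H](c2cc(OC)c4c(c2)[C@@H](c2cc(OC(C)=O)cc(OC(C)=O)c2)[C@H](c2ccc(OC)cc2)O4)[C@@H](c2ccc(OC)cc2)O3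
F5 | step 10 | 5-[(2R,3R)-7-methoxy-5-[(2S,3S)-6-methoxy-2-(4-methoxyphenyl)-4-[(E)-2-(4-methoxyphenyl)ethenyl]-2,3-dihydro-1-benzofuran-3-yl]-2-(4-methoxyphenyl)-2,3-dihydro-1-benzofuran-3-yl]benzene-1,3-diol | COc1ccc(/C=C/c2cc(OC)cc3c2[C@H](c2cc(OC)c4c(c2)[C@@H](c2cc(O)cc(O)c2)[C@H](c2ccc(OC)cc2)O4)[C@@H](c2ccc(OC)cc2)O3)cc1
F6 | step 12 | (2S,3S)-3-[(2R,3R)-3-(3,5-dihydroxyphenyl)-7-hydroxy-2-(4-hydroxyphenyl)-2,3-dihydro-1-benzofuran-5-yl]-6-hydroxy-2-(4-hydroxyphenyl)-2,3-dihydro-1-benzofuran-4-yl trifluoromethanesulfonate | FC(F)(F)S(=O)(=O)Oc2cc(O)cc3c2[C@H](c2cc(O)c4c(c2)[C@@H](c2cc(O)cc(O)c2)[C@H](c2ccc(O)cc2)O4)[C@@H](c2ccc(O)cc2)O3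
F7 | step 12 | 4-[(E)-2-(4,4,5,5-tetramethyl-1,3,2-dioxaborolan-2-yl)ethenyl]phenol (purchased) | Oc1ccc(/C=C/B2OC(C)(C)C(C)(C)O2)cc1
F8 | step 4 | (2S,3S)-3-[4-(benzyloxy)-3-methoxy-5-nitrophenyl]-6-methoxy-2-(4-methoxyphenyl)-2,3-dihydro-1-benzofuran-4-ol | Oc1cc(OC)cc2c1[C@H](c1cc(OC)c(OCc3ccccc3)c([N+](=O)[O-])c1)[C@@H](c1ccc(OC)cc1)O2
F9 | step 8 | (2S,3S)-3-[3-amino-4-(benzyloxy)-5-methoxyphenyl]-6-methoxy-2-(4-methoxyphenyl)-2,3-dihydro-1-benzofuran-4-yl trifluoromethanesulfonate | FC(F)(F)S(=O)(=O)Oc1cc(OC)cc2c1[C@H](c1cc(OC)c(OCc3ccccc3)c(N)c1)[C@@H](c1ccc(OC)cc1)O2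
A1 | alternative 1 | 2-[2-(2-bromo-3-methoxyphenyl)-2-(3,5-dimethoxyphenyl)-1-(4-methoxyphenyl)ethyl]-4,5-dicyclohexyl-1,3,2-dioxaborolane, C2' and C3' configured as in the target | COc1cccc([C@@H](c2cc(OC)cc(OC)c2)[C@H](c2ccc(OC)cc2)B2O[C@H](C3CCCCC3)[C@@H](C3CCCCC3)O2)c1Br
A2 | alternative 1 | 2-[(2-bromo-3-methoxyphenyl)(3,5-dimethoxyphenyl)methyl]-4,5-dicyclohexyl-1,3,2-dioxaborolane, C3' configured as in the target | COc1cccc([C@@H](c2cc(OC)cc(OC)c2)B2O[C@H](C3CCCCC3)[C@@H](C3CCCCC3)O2)c1Br
A3 | alternative 2 | (2S,3S)-3-[4-(benzyloxy)-3-methoxyphenyl]-2-(4-methoxyphenyl)-4-[(E)-2-(4-methoxyphenyl)ethenyl]-2,3-dihydro-1-benzofuran-6-ol | COc1ccc(/C=C/c2cc(O)cc3c2[C@H](c2cc(OC)c(OCc4ccccc4)cc2)[C@@H](c2ccc(OC)cc2)O3)cc1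
A4 | alternative 2 | 5-[4-(benzyloxy)-3-methoxyphenyl]-4-diazo-6-(ethynyloxy)-6-(4-methoxyphenyl)-2-[(E)-2-(4-methoxyphenyl)ethenyl]hex-1-en-3-one, C5 and C6 configured as C3 and C2 of the target | C=C(/C=C/c1ccc(OC)cc1)C(=O)C(=[N+]=[N-])[C@H](c1cc(OC)c(OCc2ccccc2)cc1)[C@@H](c1ccc(OC)cc1)OC#C
A5 | alternative 3 | methyl (2R,3R)-3-(3,5-dimethoxyphenyl)-7-methoxy-2-(4-methoxyphenyl)-2,3-dihydro-1-benzofuran-5-carboxylate | COC(=O)c1cc(OC)c2c(c1)[C@@H](c1cc(OC)cc(OC)c1)[C@H](c1ccc(OC)cc1)O2
A6 | alternative 3 | methyl 4-(3,5-dimethoxyphenyl)-8-methoxy-3-(4-methoxyphenyl)-2-oxo-3,4-dihydro-2H-1-benzopyran-6-carboxylate, C4 configured as C3' of the target | COC(=O)c1cc(OC)c2c(c1)[C@@H](c1cc(OC)cc(OC)c1)C(c1ccc(OC)cc1)C(=O)O2
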